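**Retrosynthetic overview**
- The plan rests on the exocyclic C5=CH double bond of the tetronate ring (O1, C2–C5). Lactone oxygen O1 and ring B lie cis across it (Z), which is the outcome of anti addition of a carboxyl O–H across an aryl alkyne.
- Target ⇒ (desilylation, oxidation of the C4 carbinol) (Z)-4-hydroxy-5-benzylidene lactone ⇒ (O1–C5 bond, 5-exo-dig, Ag2CO3) 2-aryl-3-hydroxy-5-arylpent-4-ynoic acid.
- Acid ⇒ (aldol bond between the later C3 and C4; allyl ester removed by zerovalent palladium) ring A allyl arylacetate + ring B arylpropynal that already carries the (R)-oxirane.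
- Ring A ester ⇒ 2,4-dihydroxyphenylacetic acid + isoprene via a temporary benzofuranone. Ring B ynal ⇒ 4-hydroxybenzaldehyde + prenyl bromide by Corey–Fuchs homologation, with Shi epoxidation at the dibromoalkene stage, so the tetronate never meets basic Oxone and O4 needs no protection.
- Order of ring formation: benzofuranone (temporary), dihydropyran of the chroman, oxirane, tetronate lactone last.

Key step: step 12

Assumption: the oxirane CH carbon of the target is R (O > CMe2 > CH2 > H), and the D-fructose-derived Shi ketone is taken to give this sense on ArCH2CH=CMe2 as it does on other 3-methylbut-2-enyl groups.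
Numbering used: tetronate O1, C2 (C=O), C3 (ring A), C4 (OH), C5 (benzylidene). Ring A is the chroman arene and ring B the benzylidene arene. TBS = tert-butyldimethylsilyl.

**Step 1**
Reactants: 1 2,4-dihydroxyphenylacetic acid
Product: 2 6-hydroxybenzofuran-2(3H)-one
Conditions: TsOH·H2O (cat.), toluene, reflux, Dean–Stark
Reagents that add atoms: none
Why: Acid-catalysed lactonization (intramolecular Fischer esterification) of an o-hydroxyphenylacetic acid is driven by azeotropic removal of water and masks the carboxyl group and the 2-OH together, so that only the 4-OH is left to direct step 2.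

**Step 2**
Reactants: 2 6-hydroxybenzofuran-2(3H)-one; 3 isoprene
Product: 5 7,7-dimethyl-3,5,6,7-tetrahydro-2H-furo[3,2-g]chromen-2-one, via 5-prenylbenzofuranone 4 (not isolated)
Conditions: sulfonic acid resin Amberlyst-15 (polystyrene–SO3H), THF–heptane, 65–70 °C, slow addition of 3
Reagents that add atoms: none
Why: In this known one-pot chroman annulation of phenols the resin protonates isoprene, the prenyl cation alkylates C5 (Friedel–Crafts; ortho to the only free OH, para to the lactone oxygen and less crowded than C7 between two oxygens), and Markovnikov hydroalkoxylation of the prenyl double bond of 4 by that OH closes the dihydropyran ring.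

**Step 3**
Reactants: 5 7,7-dimethyl-3,5,6,7-tetrahydro-2H-furo[3,2-g]chromen-2-one
Product: 6 allyl 2-(7-hydroxy-2,2-dimethylchroman-6-yl)acetate
Conditions: allyl alcohol (solvent), TsOH·H2O (cat.), 60 °C; NaHCO3 before concentration
Reagents that add atoms: allyl alcohol, C=CCO
Why: Acid-catalysed transesterification of the aryl lactone in neat allyl alcohol should lie on the side of the open hydroxy ester, as in Fischer esterification of o-hydroxyphenylacetic acids, and brings in an ester that can later be removed without hydroxide, strong acid or fluoride.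

**Step 4**
Reactants: 6 allyl 2-(7-hydroxy-2,2-dimethylchroman-6-yl)acetate
Product: 7 allyl 2-[7-(TBS-oxy)-2,2-dimethylchroman-6-yl]acetate
Conditions: TBSCl, imidazole, DMF, rt
Reagents that add atoms: TBSCl, CC(C)(C)[Si](C)(C)Cl
Why: Imidazole-promoted silylation of the phenol is faster than relactonization and shields the oxygen during enolate formation and the later oxidation.

**Step 5**
Reactants: 8 4-hydroxybenzaldehyde; 9 prenyl bromide
Product: 10 4-hydroxy-3-(3-methylbut-2-enyl)benzaldehyde
Conditions: KOH, H2O, rt
Reagents that add atoms: none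
Why: Alkylation of the ambident phenoxide in water, where hydrogen bonding blocks the oxygen, shifts part of the attack of the allylic bromide to the ortho carbon (known direct C-prenylation of this aldehyde), and the outcome of competing O-alkylation is removed by extracting phenol 10 into base.

**Step 6**
Reactants: 10 4-hydroxy-3-(3-methylbut-2-enyl)benzaldehyde
Product: 11 4-(TBS-oxy)-3-(3-methylbut-2-enyl)benzaldehyde
Conditions: TBSCl, imidazole, CH2Cl2, rt
Reagents that add atoms: TBSCl, CC(C)(C)[Si](C)(C)Cl
Why: Standard silylation of a phenol, chosen so that both phenols of the target can be freed together by fluoride at the end.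

**Step 7**
Reactants: 11 4-(TBS-oxy)-3-(3-methylbut-2-enyl)benzaldehyde
Product: 12 tert-butyl[4-(2,2-dibromovinyl)-2-(3-methylbut-2-enyl)phenoxy]dimethylsilane
Conditions: CBr4, PPh3, CH2Cl2, 0 °C
Reagents that add atoms: carbon tetrabromide, BrC(Br)(Br)Br
Why: First stage of the Corey–Fuchs homologation, in which the ylide Ph3P=CBr2 formed in the flask olefinates the aldehyde in a Wittig reaction while neither the prenyl group nor the aryl silyl ether reacts.

**Step 8**
Reactants: 12 tert-butyl[4-(2,2-dibromovinyl)-2-(3-methylbut-2-enyl)phenoxy]dimethylsilane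
Product: 13 (R)-tert-butyl{4-(2,2-dibromovinyl)-2-[(3,3-dimethyloxiran-2-yl)methyl]phenoxy}dimethylsilane
Conditions: 1,2:4,5-di-O-isopropylidene-β-D-erythro-2,3-hexodiulo-2,6-pyranose (Shi ketone from D-fructose, 30 mol %), Oxone (2KHSO5·KHSO4·K2SO4), K2CO3, Bu4NHSO4 (cat.), MeCN–dimethoxymethane, aq. Na2B4O7/Na2H2EDTA buffer (pH about 10.5), 0 °C
Reagents that add atoms: potassium peroxymonosulfate (active part of Oxone), [K+].[O-]S(=O)(=O)OO
Why: Shi asymmetric epoxidation, in which the chiral dioxirane from the D-fructose-derived ketone transfers oxygen through a spiro transition state to the electron-rich trisubstituted prenyl double bond on the face that makes the oxirane CH carbon R, while the electron-poor dibromoalkene is inert to the electrophilic oxidant and the ortho-shielded aryl silyl ether should last the short exposure to base at 0 °C.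

**Step 9**
Reactants: 13 (R)-tert-butyl{4-(2,2-dibromovinyl)-2-[(3,3-dimethyloxiran-2-yl)methyl]phenoxy}dimethylsilane
Product: 15 (R)-3-{4-(TBS-oxy)-3-[(3,3-dimethyloxiran-2-yl)methyl]phenyl}prop-2-ynal, via lithium acetylide 14 (not isolated)
Conditions: n-BuLi (2.1 equiv), THF, −78 °C; DMF, −78 → 0 °C; poured into cold 10% aq. KH2PO4/MTBE
Reagents that add atoms: N,N-dimethylformamide, CN(C)C=O
Why: Second stage of the Corey–Fuchs homologation (bromine–lithium exchange, 1,2-shift with loss of LiBr, deprotonation) gives acetylide 14, which is formylated by DMF, the oxirane being inert to organolithiums at −78 °C without a Lewis acid and the inverse phosphate quench keeping dimethylamine from adding to the ynal.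

**Step 10**
Reactants: 7 allyl 2-[7-(TBS-oxy)-2,2-dimethylchroman-6-yl]acetate; 15 (R)-3-{4-(TBS-oxy)-3-[(3,3-dimethyloxiran-2-yl)methyl]phenyl}prop-2-ynal
Product: 17 allyl 2-[7-(TBS-oxy)-2,2-dimethylchroman-6-yl]-3-hydroxy-5-{4-(TBS-oxy)-3-[(R)-(3,3-dimethyloxiran-2-yl)methyl]phenyl}pent-4-ynoate (mixture at C2 and C3), via lithium enolate 16 (not isolated)
Conditions: LiN(iPr)2 (1.05 equiv), THF, −78 °C; 15, −78 °C; AcOH/THF quench at −78 °C
Reagents that add atoms: none
Why: Aldol addition of the lithium enolate of an arylacetate to the aldehyde carbonyl of an ynal (kinetic 1,2-addition at −78 °C) forms the C2–C3 bond, the cold acidic quench forestalls retro-aldol cleavage, and the two new centres are left uncontrolled because both become trigonal in step 13.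

**Step 11**
Reactants: 17 allyl 2-aryl-3-hydroxy-5-arylpent-4-ynoate
Product: 18 2-[7-(TBS-oxy)-2,2-dimethylchroman-6-yl]-3-hydroxy-5-{4-(TBS-oxy)-3-[(R)-(3,3-dimethyloxiran-2-yl)methyl]phenyl}pent-4-ynoic acid (mixture at C2 and C3)
Conditions: Pd(PPh3)4 (5 mol %), morpholine, THF, rt; cold pH 4 citrate wash
Reagents that add atoms: none
Why: Tsuji–Trost deallylation, in which zerovalent palladium ionises the allyl ester and morpholine captures the π-allyl fragment, frees the acid under conditions too mild for retro-aldol cleavage, loss of water, desilylation or oxirane opening, all of which saponification would risk.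

**Step 12**
Reactants: 18 2-aryl-3-hydroxy-5-arylpent-4-ynoic acid
Product: 19 (Z)-3-[7-(TBS-oxy)-2,2-dimethylchroman-6-yl]-4-hydroxy-5-{4-(TBS-oxy)-3-[(R)-(3,3-dimethyloxiran-2-yl)methyl]benzylidene}dihydrofuran-2(3H)-one (mixture at C3 and C4)
Conditions: Ag2CO3 (10 mol %), toluene, rt, dark
Reagents that add atoms: none
Why: Ag2CO3 turns acid 18 into its silver carboxylate, monovalent silver binds the triple bond, the carboxylate oxygen attacks the nearer alkyne carbon from the face opposite to the metal, and protonolysis of the vinylsilver species by a further molecule of acid places hydrogen trans to oxygen, so that O1 and ring B end up cis (Z). This is the known silver-catalysed cycloisomerization of 4-alkynoic acids to (Z)-5-ylidenebutyrolactones. The one ring that closes, the five-membered lactone, does so in the 5-exo-dig mode with formation of the O1–C5 bond. No new stereocentre arises; the only new stereo-element is the double bond geometry, fixed by the anti addition, and the centres at C3 and C4 are carried as a mixture that step 13 erases. The step needs 5-exo over 6-endo closure although the electron-rich ring B polarises the alkyne towards its aryl-bearing carbon, and this is secured by the two-atom sp3 tether with its two substituents, by the propargylic C–O bond, which is known to speed up exo closure under silver catalysis, and by the absence of a carbonyl group conjugated to the alkyne. The soft catalyst, the apolar solvent and room temperature should leave the oxirane, the silyl ethers and the β-hydroxy lactone, which is prone to loss of water, untouched.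

**Step 13**
Reactants: 19 (Z)-3-aryl-4-hydroxy-5-benzylidenedihydrofuran-2(3H)-one
Product: 20 (Z)-3-[7-(TBS-oxy)-2,2-dimethylchroman-6-yl]-4-hydroxy-5-{4-(TBS-oxy)-3-[(R)-(3,3-dimethyloxiran-2-yl)methyl]benzylidene}furan-2(5H)-one
Conditions: Dess–Martin periodinane (1.1 equiv), CH2Cl2, 0 °C → rt, dark
Reagents that add atoms: none
Why: Dess–Martin oxidation of a β-hydroxy carbonyl compound to the 1,3-dicarbonyl stage under nearly neutral conditions gives the β-keto lactone, which enolises at once to the conjugated tetronic acid and thereby erases the C3 and C4 centres, only a small excess of oxidant being used to avoid further oxidation at C3.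

**Step 14**
Reactants: 20 bis-TBS tetronic acid
Product: 21 target, (Z)-4-hydroxy-3-(7-hydroxy-2,2-dimethylchroman-6-yl)-5-{4-hydroxy-3-[(R)-(3,3-dimethyloxiran-2-yl)methyl]benzylidene}furan-2(5H)-one
Conditions: Bu4NF/AcOH (1:1, 3 equiv each), THF, 0 °C, short contact, dark; cold pH 3–4 citrate wash
Reagents that add atoms: none
Why: Fluoride desilylation cleaves both aryl O–Si bonds within a short time at 0 °C, and the acetic acid protonates each phenoxide as it forms so that the ring B oxygen cannot open the neighbouring oxirane, while the Z double bond and the R centre are not touched.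

**Compound list**
1 | 2,4-dihydroxyphenylacetic acid | OC(=O)Cc1ccc(O)cc1O | starting material
2 | 6-hydroxybenzofuran-2(3H)-one | O=C1Cc2ccc(O)cc2O1 | intermediate
3 | isoprene | C=CC(C)=C | starting material
4 | 6-hydroxy-5-(3-methylbut-2-enyl)benzofuran-2(3H)-one (not isolated) | O=C1Cc2cc(CC=C(C)C)c(O)cc2O1 | intermediate
5 | 7,7-dimethyl-3,5,6,7-tetrahydro-2H-furo[3,2-g]chromen-2-one | CC1(C)CCc2cc3CC(=O)Oc3cc2O1 | intermediate
6 | allyl 2-(7-hydroxy-2,2-dimethylchroman-6-yl)acetate | C=CCOC(=O)Cc1cc2CCC(C)(C)Oc2cc1O | intermediate
7 | allyl 2-[7-(TBS-oxy)-2,2-dimethylchroman-6-yl]acetate | C=CCOC(=O)Cc1cc2CCC(C)(C)Oc2cc1O[Si](C)(C)C(C)(C)C | intermediate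
8 | 4-hydroxybenzaldehyde | O=Cc1ccc(O)cc1 | starting material
9 | prenyl bromide (1-bromo-3-methylbut-2-ene) | CC(C)=CCBr | starting material
10 | 4-hydroxy-3-(3-methylbut-2-enyl)benzaldehyde | O=Cc1ccc(O)c(CC=C(C)C)c1 | intermediate
11 | 4-(TBS-oxy)-3-(3-methylbut-2-enyl)benzaldehyde | O=Cc1ccc(O[Si](C)(C)C(C)(C)C)c(CC=C(C)C)c1 | intermediate
12 | tert-butyl[4-(2,2-dibromovinyl)-2-(3-methylbut-2-enyl)phenoxy]dimethylsilane | BrC(Br)=Cc1ccc(O[Si](C)(C)C(C)(C)C)c(CC=C(C)C)c1 | intermediate
13 | (R)-tert-butyl{4-(2,2-dibromovinyl)-2-[(3,3-dimethyloxiran-2-yl)methyl]phenoxy}dimethylsilane | BrC(Br)=Cc1ccc(O[Si](C)(C)C(C)(C)C)c(C[C@H]2OC2(C)C)c1 | intermediate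
14 | lithium acetylide of the ring B fragment, oxirane R (not isolated) | [Li]C#Cc1ccc(O[Si](C)(C)C(C)(C)C)c(C[C@H]2OC2(C)C)c1 | intermediate
15 | (R)-3-{4-(TBS-oxy)-3-[(3,3-dimethyloxiran-2-yl)methyl]phenyl}prop-2-ynal | O=CC#Cc1ccc(O[Si](C)(C)C(C)(C)C)c(C[C@H]2OC2(C)C)c1 | intermediate
16 | lithium enolate of 7 (not isolated) | [Li]OC(OCC=C)=Cc1cc2CCC(C)(C)Oc2cc1O[Si](C)(C)C(C)(C)C | intermediate
17 | allyl 2-(ring A aryl)-3-hydroxy-5-(ring B aryl)pent-4-ynoate, oxirane R, mixture at C2/C3 | C=CCOC(=O)C(c1cc2CCC(C)(C)Oc2cc1O[Si](C)(C)C(C)(C)C)C(O)C#Cc1ccc(O[Si](C)(C)C(C)(C)C)c(C[C@H]2OC2(C)C)c1 | intermediate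
18 | 2-(ring A aryl)-3-hydroxy-5-(ring B aryl)pent-4-ynoic acid, oxirane R, mixture at C2/C3 | OC(=O)C(c1cc2CCC(C)(C)Oc2cc1O[Si](C)(C)C(C)(C)C)C(O)C#Cc1ccc(O[Si](C)(C)C(C)(C)C)c(C[C@H]2OC2(C)C)c1 | intermediate
19 | (Z)-3-aryl-4-hydroxy-5-benzylidenedihydrofuran-2(3H)-one, oxirane R, mixture at C3/C4 | O=C1O/C(=C\c2ccc(O[Si](C)(C)C(C)(C)C)c(C[C@H]3OC3(C)C)c2)C(O)C1c1cc2CCC(C)(C)Oc2cc1O[Si](C)(C)C(C)(C)C | intermediate
20 | bis-TBS ether of the target (Z, R) | CC1(C)CCc2cc(C3=C(O)/C(=C/c4ccc(O[Si](C)(C)C(C)(C)C)c(C[C@H]5OC5(C)C)c4)OC3=O)c(O[Si](C)(C)C(C)(C)C)cc2O1 | intermediate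
21 | CNP0384423.1 (Z, R) | CC1(C)CCc2cc(C3=C(O)/C(=C/c4ccc(O)c(C[C@H]5OC5(C)C)c4)OC3=O)c(O)cc2O1 | target

**Step count and risks**
Total step count: 14. Longest linear sequence: 10 steps (8 → 21, steps 5–14). The ring A branch is 9 steps (steps 1–4 and 10–14).

*Step 12.*
- What may go wrong: turnover on the hindered internal alkyne may be slow. Closure at the aryl-bearing alkyne carbon (six-membered mode) or base-induced loss of water from the new β-hydroxy lactone could then compete.
- Fallback, from 18 back to 19: acid 18 would be treated with I2 and NaHCO3 in MeCN at 0 °C in the dark. This iodonium-induced anti addition is the known halolactonization of alkynoic acids to halo enol lactones. It is fast and irreversible and should give the (E)-iodo enol lactone F1, in which O1 and iodine are trans.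
- Hydrodeiodination with Bu3SnH and Pd(PPh3)4 in THF at rt replaces vinylic iodine by hydrogen with retention. It returns 19 with O1 and ring B cis.
- Should the six-membered mode persist, the detour given under step 13 applies.

*Step 13.*
- What may go wrong: β-elimination of the carbinol once it is bound to pentavalent iodine, or further oxidation of the enolic product at C3.
- Fallback, from 7 and 13 back to 20: C4 enters as a ketone, no carbinol is ever formed, and steps 10–13 are bypassed.
- Ester 7 would be converted with MeNH(OMe)·HCl and iPrMgCl (THF, −20 °C) into the Weinreb amide F2.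
- Acetylide 14, made from 13 as in step 9, would be added to F2 at −78 °C to give the benzyl alkynyl ketone F3.
- The known silver-catalysed carboxylative cyclization of such ynones would follow (AgO2CPh cat., 7-methyl-1,5,7-triazabicyclo[4.4.0]dec-5-ene, CO2 under pressure, MeCN, rt). The enolate captures CO2 at the benzylic carbon, and the β-keto carboxylate adds anti and 5-exo-dig to the silver-bound alkyne. This gives 20 after a mild acidic work-up.

*Step 14.*
- What may go wrong: intramolecular opening of the oxirane by the ring B phenoxide released ortho to it, or acid-induced opening of the oxirane during work-up.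
- Fallback, from 20 back to 21: desilylation would be run with Bu4NF in the presence of excess Ac2O (THF, 0 °C). This is the known fluoride-mediated exchange of silyl ethers for acetates. Each phenoxide is acetylated as it is released and O4 is acetylated as well, giving the triacetate F4.
- The acetates would then be removed under neutral conditions with NH4OAc in aqueous MeOH at rt, the known neutral deprotection of aromatic acetates. The phenols then appear only in their protonated form, and 21 results.

**Further compounds**
F1 | step 12 | (E)-3-[7-(TBS-oxy)-2,2-dimethylchroman-6-yl]-4-hydroxy-5-{iodo[4-(TBS-oxy)-3-((R)-(3,3-dimethyloxiran-2-yl)methyl)phenyl]methylidene}dihydrofuran-2(3H)-one | O=C1O/C(=C(/I)c2ccc(O[Si](C)(C)C(C)(C)C)c(C[C@H]3OC3(C)C)c2)C(O)C1c1cc2CCC(C)(C)Oc2cc1O[Si](C)(C)C(C)(C)C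
F2 | step 13 | N-methoxy-N-methyl-2-[7-(TBS-oxy)-2,2-dimethylchroman-6-yl]acetamide | CON(C)C(=O)Cc1cc2CCC(C)(C)Oc2cc1O[Si](C)(C)C(C)(C)C
F3 | step 13 | 1-[7-(TBS-oxy)-2,2-dimethylchroman-6-yl]-4-{4-(TBS-oxy)-3-[(R)-(3,3-dimethyloxiran-2-yl)methyl]phenyl}but-3-yn-2-one | O=C(Cc1cc2CCC(C)(C)Oc2cc1O[Si](C)(C)C(C)(C)C)C#Cc1ccc(O[Si](C)(C)C(C)(C)C)c(C[C@H]2OC2(C)C)c1
F4 | step 14 | triacetate of the target (Z, R; acetates on O4 and on both phenols) | CC1(C)CCc2cc(C3=C(OC(C)=O)/C(=C/c4ccc(OC(C)=O)c(C[C@H]5OC5(C)C)c4)OC3=O)c(OC(C)=O)cc2O1
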